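## The problem

The target is a caged acylphloroglucinol. The numbering used throughout is: ring A is C1(benzoyl)–C2(=O)–C3–C4(=O)–C5(geranyl)–C9(=O); ring B is C1–C9–C5–C6H2–C7H–C8Me2; the bridge C10H2–C11H ties C7 to C3 and closes the seven-membered ring C (C3–C4–C5–C6–C7–C10–C11) of a homoadamantane; the cyclopentane ring D (C3–C11–C12Me2–C13H2–C14H2) is fused on the bridge bond C3–C11. Four of the five stereocentres (C1, C3, C5, C7) are cage bridgeheads: once C7 is fixed, bridges to C5 and C1 can only close on the face of ring B that carries the C10 arm, so C7 can control both. The fifth centre, C11, decides on which side of the cage ring D lies; in the target C12 points to the C2/C1/C8 side, which on ring D means the C2 carbonyl is cis and the C4 carbonyl trans to C10. C11 can therefore control C3 (an electrophile entering a C3 enolate anti to the C10 arm becomes C4), but C7 and C11 are separated by the free methylene C10 and cannot control each other, so one of them must be set by a reagent in the presence of the other. The three ring ketones are flanked by the quaternary carbons C1, C3, C5, C8 and C12, every bond to them is hindered, and the non-enolisable tricarbonyl array is open to retro-Claisen cleavage by nucleophiles; the geranyl chain with its two trisubstituted alkenes will not survive strong acid, electrophilic oxidants or hydrogenation, and the benzoyl group sits on a bridgehead beside C8. The feature that invites a carbenoid approach is ring D: it carries no functional group, C3 is α to the C2 carbonyl, C11 is the fifth atom from C3 along C14–C13–C12, and the quaternary C12 offers only methyl hydrogens as competitors, which is the pattern of a 1,5 C–H insertion.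

## Retrosynthesis

**C1–benzoyl (25 ⇒ 23, through 24).** The exocyclic bond from C1 to the benzoyl carbon is cut first. Carrying the benzoyl group from the start would make C1 a hindered, stabilised diketone carbon that has to be bonded to C2 beside C8. In the debenzoyl trione 23 the C1 hydrogen is the only acidic one and lies between two carbonyl groups. The forward step asks for bridgehead lithiation to 24 and acylation on carbon without attack on the three ketones.

**Ring A, C1–C2 (23 ⇒ 22).** Of the ring A bonds, C1–C2 is the one whose two ends are already differentiated in a simple precursor: C2 is the ester carbon that C3 has carried since the diazo ester, and in diketo ester 22 C1 is the only enolisable carbon. Cutting C3–C4 or C4–C5 here instead would leave a quaternary carbon to be made in the cage-closing step. The precursor has one ring and one stereocentre fewer. The forward Claisen closure must outrun reopening by the methoxide it releases.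

**C5–geranyl (22 ⇒ 20 + 21).** The chain is removed next, so that in the synthetic direction the carbenoid, the amide base, the chromium oxidant and the copper hydride never meet the 1,5-diene. In β-diketone 20 C5 is the only carbon between two ketones, so allylation with geranyl acetate 21 is regiochemically unambiguous and the bicyclic frame leaves one position open. Placing the chain on the enone before ring C closes would cost a halogenation and a cross-coupling.

**Ring C, C4–C5 (20 ⇒ 19 ⇒ 18).** After adjusting C4 to the carbinol 19, the seven-membered ring is opened at C4–C5 by an aldol disconnection. Against C3–C4 this keeps the quaternary C3 out of the ring-forming step; against C7–C10 or C10–C11 it uses carbonyl polarity that is already there. In enone aldehyde 18 the C5 enolate is available regiospecifically by conjugate hydride addition, which a saturated C9 ketone with two α-methylene groups would not allow. The forward step must close a seven-membered ring; C5 is set by the tether from C7 and the C4 carbinol centre is erased by oxidation.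

**C9 oxygen and C3–C4 (18 ⇒ 17 ⇒ 15, through 16).** The C9 carbonyl is traced to allylic oxidation of the C5=C6 alkene of 17. That alkene is exactly what the substitution that sets C7 leaves behind, so no extra functional group has to be carried. C4 is then cut from C3 as a formyl cation equivalent: lithium enolate 16 of ester 15 should be attacked anti to the C10 arm, which makes the new carbon C4 (trans to C10) and leaves the ester carbon as C2 (cis), as the cage requires. Both operations come before the enone exists, because an enone would not tolerate the amide base.

**Ring D, C3–C11 (15 ⇒ 14).** This is the key cut. Ring D is opened at the only ring bond that joins a carbon α to a carbonyl to an unfunctionalised methylene five atoms away. Neighbouring cuts (C11–C12, C12–C13) would need a nucleophile or electrophile at a neopentyl centre. The precursor, diazo ester 14, is an open chain on a cyclohexene with a single stereocentre. The forward insertion must choose C11 over the C12 methyl groups, one C11 hydrogen over the other, and insertion over hydride shift.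

**Diazo ester (14 ⇒ 13 ⇒ 11 + 12).** The diazo group is traced to deacylative diazo transfer on the 2-alkylacetoacetate 13. C3–C14 is cut as an alkylation of methyl acetoacetate 12 by iodide 11. C3 and C2 thus arrive as a two-carbon unit that carries the handle for diazo transfer.

**C7–C10 (11 ⇒ 10 ⇒ 9 ⇒ 7 + 4, through 8).** Functional group changes lead back to silyl ether 9. The bond from C7 to the chain is cut as an anti SN2′ substitution of picolinate 7 by Grignard reagent 8, made from bromide 4. This sets C7 by chirality transfer from a carbinol centre, next to the gem-dimethyl carbon, and places the alkene at C5=C6. A conjugate addition to the enone would reach the same bond but would need a further operation to place the alkene.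

**Building blocks (7 ⇒ 6 ⇒ 5; 4 ⇒ 3 ⇒ 2 ⇒ 1).** Picolinate 7 comes from allylic alcohol 6, the CBS reduction product of enone 5. Bromide 4 comes from the symmetric diol 2 through its monosilyl ether 3; diol 2 is the reduction product of anhydride 1, whose quaternary carbon becomes C12.

## Roads not taken

Alternative 1: This plan cuts C3–C11 and C12–C13 together, back to A2, a complete ring A/ring B trione enol that carries a 2,3-epoxy-3-methylbutyl arm on C7 and a (Z)-2-silylvinyl group on enolic C3.
- Forward key step: SnCl4 would open the epoxide by attack of C3 on C11 (ring C). The tertiary C12–O bond would then ionise and the cation would be trapped at C13 by the vinylsilane (ring D), giving the cyclopentene A1. The C13=C14 bond of A1 must finally be hydrogenated to reach 25.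
- Merits: two rings and two C–C bonds in one operation, on a bicyclic core of a familiar kind. The benzoyl and geranyl groups are in place before the cage closes, so no bridgehead acylation is needed. In that respect it is better than the chosen plan, which pays for its late benzoylation with a bridgehead lithiation.
- Weak points: C3 must attack the secondary epoxide carbon in a seven-membered closure, whereas Lewis acid activation puts positive charge on tertiary C12 and the enol oxygen is the more usual nucleophile toward such epoxides. Ionising the C12 oxygen function needs forcing Lewis acidity in a molecule whose geranyl chain is itself a cation–olefin substrate. The epoxide must be made selectively beside two other trisubstituted alkenes. The last hydrogenation must pick a cyclopentene flanked by two quaternary carbons over the geranyl alkenes.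
- Comparison: the chosen plan is longer, but it builds ring D on an open chain where the only competition is among C–H bonds, and it keeps the geranyl group away from every electrophilic step.

Alternative 2: This plan cuts C3–C11 and C1–C2 together, opening the seven-membered carbocycle C1–C2–C3–C11–C10–C7–C8 (ring E) and ring D back to the enyne A4. In A4 a terminal alkyne is tethered through C14–C13–C12 to a 1-siloxy-2,2-dimethyl-1-vinylcyclopropane.
- Forward key step: [Rh(cod)2]SbF6 with BINAP would effect the intramolecular (5+2) cycloaddition to the hydroazulene A3, with C11 as the only stereocentre.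
- Merits: two rings and two bonds form catalytically, there is no counterpart of the hydride-shift and site-selectivity questions of a carbenoid insertion, and the 5–7 bicycle is reached in fewer steps than the eleven that lead to 15. In these respects it is the better road.
- Weak points: the vinyl carbon that becomes C11 is attached to quaternary C12. The cyclopropane must cleave at its unsubstituted carbon so that C8 stays on C7. The cyclopropane carbon C7 is stereogenic and racemic in A4, so the catalyst has to overrule it. Above all, A3 holds only ring D and seven cage carbons: C4, C5, C6 and C9, the geranyl and benzoyl groups and the quaternisation of C3 at an alkene carbon all remain.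
- Comparison: against the quicker start the chosen plan sets a key-step product 15 that already has ring B attached through C10 with C7 defined, so that only C4, the geranyl group and the benzoyl group have to be added.

Alternative 3: This plan cuts ring A through C3–C4 and C1–C9, back to A7 and A6. A7 is the C2 silyl enol ether of the ring E/ring D bicycle with an exocyclic methylene on C7; A6 is geranylmalonyl dichloride.
- Forward key step: acylation at C3 by one acid chloride, then, with aqueous KOH and a phase-transfer salt, acylation at C1, to give the enol trione A5 (Effenberger annulation). Ring B would follow by joining the methylene carbon on C7 to C5, and C1 would then be benzoylated.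
- Merits: C4, C5, C9 and the geranyl group arrive in one reagent and two C–C bonds form in one step. This is more convergent than the four separate operations (steps 12, 14, 16 and 17) of the chosen plan, and the reaction type is the standard entry to bicyclic triones.
- Weak points: the first acylation must create the quaternary ring-fusion carbon C3 from a tetrasubstituted enol ether, and on the face trans to C10, with no obvious control element. The second must occur at C1 beside the C8 gem-dimethyl group. Monosubstituted malonyl dichlorides are prone to ketene formation, and the annulation is low-yielding even on simple enol ethers. The geranyl group is present before ring B is closed onto an unactivated 1,1-disubstituted alkene.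
- Comparison: the chosen plan answers with a regiochemically defined enolate for each bond (C3 from the ester, C5 from the enone, C1 as the last α-carbon), at the cost of linearity.

Key step: step 11

Assumption: one enantiomer of Rh2(PTTL)4 is taken to select the C11 hydrogen that leads to (2S)-15; the sense of induction is not assigned in advance.
Assumption: only species prepared as stoichiometric reagents or anions in an operation of their own (8, 16, 24) are counted as non-isolated compounds; metal-bound species that arise and are consumed within one operation (the organocopper from 8, the rhodium carbenoid, the enolates of steps 14 and 17) are treated as mechanism.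

## Route

Step 1
Reactants: 1 3,3-dimethylglutaric anhydride
Product: 2 3,3-dimethylpentane-1,5-diol
Conditions: LiAlH4, THF, 0 °C → reflux; aq NaOH
Reagents that add atoms: none
Why: Exhaustive hydride reduction of a cyclic anhydride to the 1,5-diol; the quaternary carbon that becomes C12 has no enolisable neighbour and no stereocentre is involved.

Step 2
Reactants: 2 3,3-dimethylpentane-1,5-diol
Product: 3 5-[(tert-butyldimethylsilyl)oxy]-3,3-dimethylpentan-1-ol
Conditions: TBSCl (1 equiv), imidazole, CH2Cl2, 0 °C; 2 in threefold excess (recovered)
Reagents that add atoms: tert-butyldimethylsilyl chloride, CC(C)(C)[Si](C)(C)Cl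
Why: Statistical monosilylation of a symmetric diol used in excess; the two hydroxyl groups are equivalent, so only the mono/bis ratio has to be controlled.

Step 3
Reactants: 3 5-[(tert-butyldimethylsilyl)oxy]-3,3-dimethylpentan-1-ol
Product: 4 [(5-bromo-3,3-dimethylpentyl)oxy](tert-butyl)dimethylsilane
Conditions: CBr4, PPh3, CH2Cl2, 0 °C
Reagents that add atoms: carbon tetrabromide, BrC(Br)(Br)Br
Why: Appel bromination of a primary alcohol under neutral conditions that leave the silyl ether intact.

Step 4
Reactants: 5 4,4-dimethylcyclohex-2-en-1-one
Product: 6 (1S)-4,4-dimethylcyclohex-2-en-1-ol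
Conditions: (R)-2-methyl-CBS-oxazaborolidine (10 mol %), catecholborane, toluene, −78 °C
Reagents that add atoms: none
Why: CBS reduction; the alkene side of the enone acts as the large group, so the (R)-catalyst should deliver hydride to the face that gives the (S)-carbinol, and catecholborane at low temperature keeps the reduction 1,2.

Step 5
Reactants: 6 (1S)-4,4-dimethylcyclohex-2-en-1-ol
Product: 7 (1S)-4,4-dimethylcyclohex-2-en-1-yl pyridine-2-carboxylate
Conditions: picolinic acid, DCC, DMAP (cat.), CH2Cl2, rt
Reagents that add atoms: picolinic acid, OC(=O)c1ccccn1
Why: Steglich esterification at oxygen; the carbinol centre is not touched.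

Step 6
Reactants: 4 [(5-bromo-3,3-dimethylpentyl)oxy](tert-butyl)dimethylsilane; 7 (1S)-4,4-dimethylcyclohex-2-en-1-yl pyridine-2-carboxylate
Product: 9 tert-butyl({5-[(1R)-6,6-dimethylcyclohex-2-en-1-yl]-3,3-dimethylpentyl}oxy)dimethylsilane, via Grignard reagent 8 (not isolated)
Conditions: Mg, THF, rt (4 → 8, 2 equiv); CuBr·SMe2 (1 equiv), THF, −40 °C; then 7, −40 → 0 °C
Reagents that add atoms: none
Why: Picolinate-directed copper-mediated allylic substitution: magnesium held between the pyridine nitrogen and the ester carbonyl activates the leaving group and steers the alkylcopper to the γ-carbon anti to the C–O bond. The (1S) carbinol configuration is thereby relayed to (R) at C7 and the alkene moves to C5=C6.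

Step 7
Reactants: 9 tert-butyl({5-[(1R)-6,6-dimethylcyclohex-2-en-1-yl]-3,3-dimethylpentyl}oxy)dimethylsilane
Product: 10 5-[(1R)-6,6-dimethylcyclohex-2-en-1-yl]-3,3-dimethylpentan-1-ol
Conditions: TBAF, THF, rt
Reagents that add atoms: none
Why: Fluoride cleavage of the only silyl ether; nothing else in the molecule responds to fluoride.

Step 8
Reactants: 10 5-[(1R)-6,6-dimethylcyclohex-2-en-1-yl]-3,3-dimethylpentan-1-ol
Product: 11 (3R)-3-(5-iodo-3,3-dimethylpentyl)-4,4-dimethylcyclohex-1-ene
Conditions: I2, PPh3, imidazole, CH2Cl2, 0 °C → rt
Reagents that add atoms: iodine, II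
Why: Appel-type iodination of a primary alcohol; the iodide carbon (C14) is one methylene away from the quaternary centre and stays open to SN2 attack.

Step 9
Reactants: 11 (3R)-3-(5-iodo-3,3-dimethylpentyl)-4,4-dimethylcyclohex-1-ene; 12 methyl acetoacetate
Product: 13 methyl 2-acetyl-7-[(1R)-6,6-dimethylcyclohex-2-en-1-yl]-5,5-dimethylheptanoate (C2 epimers)
Conditions: K2CO3, DMF, 60 °C; 12 in 1.5-fold excess
Reagents that add atoms: none
Why: Acetoacetic ester alkylation with a primary iodide forms C3–C14; the excess of 12 suppresses dialkylation and the new centre is removed in the next step.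

Step 10
Reactants: 13 methyl 2-acetyl-7-[(1R)-6,6-dimethylcyclohex-2-en-1-yl]-5,5-dimethylheptanoate
Product: 14 methyl 2-diazo-7-[(1R)-6,6-dimethylcyclohex-2-en-1-yl]-5,5-dimethylheptanoate
Conditions: p-ABSA, DBU, MeCN, 0 °C → rt
Reagents that add atoms: 4-acetamidobenzenesulfonyl azide, CC(=O)Nc1ccc(cc1)S(=O)(=O)N=[N+]=[N-]
Why: Deacylative (Regitz) diazo transfer: the enolate of the 2-alkylacetoacetate attacks the sulfonyl azide and the triazene collapses with loss of the acetyl group to the sulfonamide, leaving the α-alkyl-α-diazo ester.

Step 11
Reactants: 14 methyl 2-diazo-7-[(1R)-6,6-dimethylcyclohex-2-en-1-yl]-5,5-dimethylheptanoate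
Product: 15 methyl (1R,2S)-2-{[(1R)-6,6-dimethylcyclohex-2-en-1-yl]methyl}-3,3-dimethylcyclopentane-1-carboxylate
Conditions: Rh2(PTTL)4 (1 mol %, used as whichever enantiomer delivers (2S)-15), toluene, −78 → −30 °C, slow addition of 14
Reagents that add atoms: none
Why: Dirhodium tetrakis(N-phthaloyl-tert-leucinate) takes up the diazo carbon of 14 and expels N2 to give an electrophilic dirhodium carbenoid at C3, which inserts into one C11–H bond through a concerted, asynchronous three-centre transition state with retention at C11. The closest known reaction type is the dirhodium carboxylate-catalysed intramolecular 1,5 C–H insertion of α-alkyl-α-diazo esters to cyclopentanecarboxylates, including its low-temperature enantioselective form with N-phthaloyl-tert-leucinate ligands. Ring D closes in the 1,5 mode: the carbenoid carbon, C14, C13, C12, C11 and the migrating hydrogen form a chair-like six-centre array that gives the five-membered ring. C11 is set by the catalyst, whose chiral carboxylate wall selects one of the two C11 hydrogens; the C7 centre is three bonds away and is not expected to bias the choice, but because it is present the two outcomes are diastereomers and the minor one can be removed. C3 should form mainly trans to the C10 arm, which is of no consequence because C3 is planarised in step 12. The step needs insertion to beat the 1,2-hydride shift from C14 (bulky carboxylate ligands, low temperature), the secondary C11–H to beat the six primary hydrogens of the C12 methyl groups at the same distance (the usual secondary over primary preference), and five-ring formation to beat the 1,6 alternative at C10. The quaternary C12 removes any 1,4 site, folds the chain toward the carbenoid and leaves the cyclohexene alkene too far away for cyclopropanation.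

Step 12
Reactants: 15 methyl (1R,2S)-2-{[(1R)-6,6-dimethylcyclohex-2-en-1-yl]methyl}-3,3-dimethylcyclopentane-1-carboxylate
Product: 17 methyl (1S,2R)-2-{[(1R)-6,6-dimethylcyclohex-2-en-1-yl]methyl}-1-formyl-3,3-dimethylcyclopentane-1-carboxylate, via lithium enolate 16 (not isolated)
Conditions: LiN(i-Pr)2, THF, −78 °C (15 → 16); HCO2Me, −78 °C; AcOH, −78 °C
Reagents that add atoms: methyl formate, COC=O
Why: Crossed Claisen formylation of an ester enolate; the tetrahedral adduct is stable at low temperature and gives the non-enolisable α-formyl ester on quenching. The electrophile should enter the planar C3 enolate anti to the C10 arm on C11, so the formyl carbon becomes C4 (trans to C10) and the ester carbon C2 (cis), whichever C3 epimer of 15 is used; the descriptor at C11 changes from S to R by priority only.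

Step 13
Reactants: 17 methyl (1S,2R)-2-{[(1R)-6,6-dimethylcyclohex-2-en-1-yl]methyl}-1-formyl-3,3-dimethylcyclopentane-1-carboxylate
Product: 18 methyl (1S,2R)-2-{[(1R)-6,6-dimethyl-4-oxocyclohex-2-en-1-yl]methyl}-1-formyl-3,3-dimethylcyclopentane-1-carboxylate
Conditions: CrO3, 3,5-dimethylpyrazole (15 equiv each), CH2Cl2, −20 °C
Reagents that add atoms: chromium trioxide, O=[Cr](=O)=O
Why: Allylic oxidation by the chromium trioxide–dimethylpyrazole complex: the methylene C9 is open whereas the methine C7 is shielded by the C8 gem-dimethyl group and the C10 arm, and oxygen should be delivered at the less hindered allylic terminus to give the C9(=O)–C5=C6 enone. The neopentyl aldehyde and the ester are inert under the anhydrous conditions.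

Step 14
Reactants: 18 methyl (1S,2R)-2-{[(1R)-6,6-dimethyl-4-oxocyclohex-2-en-1-yl]methyl}-1-formyl-3,3-dimethylcyclopentane-1-carboxylate
Product: 19 tricyclic hydroxy keto ester (ring C closed: C3–CO2Me, C4–OH, C5–H, C9=O; C4 epimers)
Conditions: [(Ph3P)CuH]6 (0.25 equiv, 1.5 equiv hydride), toluene, −40 → 0 °C; aq NH4Cl
Reagents that add atoms: none
Why: Reductive aldol cyclisation: conjugate hydride transfer from copper to C6 gives the C5–C9 copper enolate regiospecifically, and this adds to the C4 aldehyde to close ring C. C5 is set by the tether, since C4 can only reach the face of ring B that carries the C10 arm on C7; the C4 carbinol centre is removed in step 15.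

Step 15
Reactants: 19 tricyclic hydroxy keto ester (ring C closed: C3–CO2Me, C4–OH, C5–H, C9=O)
Product: 20 tricyclic β-diketo ester (C4=O, C9=O, C5–H, C3–CO2Me)
Conditions: Dess–Martin periodinane, NaHCO3, CH2Cl2, rt
Reagents that add atoms: none
Why: Dess–Martin oxidation of a β-hydroxy ketone to the 1,3-diketone under buffered, non-basic conditions that avoid retro-aldol opening of ring C.

Step 16
Reactants: 20 tricyclic β-diketo ester (C4=O, C9=O, C5–H, C3–CO2Me); 21 geranyl acetate
Product: 22 C5-geranyl tricyclic β-diketo ester
Conditions: Pd(PPh3)4 (5 mol %), Cs2CO3, THF, 40 °C; 21 (1.2 equiv)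
Reagents that add atoms: none
Why: Tsuji–Trost allylation: C5 is the only carbon between two ketones, and its soft enolate attacks the geranyl π-allyl palladium complex at the unsubstituted terminus and on carbon. The bicyclic frame leaves only the outward position on C5, so the configuration from step 14 is kept, and the E alkene should be retained.

Step 17
Reactants: 22 C5-geranyl tricyclic β-diketo ester
Product: 23 debenzoyl target (homoadamantane trione with C1–H)
Conditions: LiTMP (2.5 equiv), THF, −78 → −20 °C; AcOH, −78 °C
Reagents that add atoms: none
Why: Intramolecular Claisen (Dieckmann-type) condensation: C1 is the only enolisable carbon of 22, and its lithium enolate, attacking along the axial direction of ring B, is acylated by the C2 ester held above it by the two bridges, which closes ring A and fixes C1. The excess of hindered amide base and the cold acidic quench limit the exposure of the trione to the methoxide that is released.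

Step 18
Reactants: 23 debenzoyl target (homoadamantane trione with C1–H)
Product: 25 CNP0168637.1 (target), via C1-lithio trione 24 (not isolated)
Conditions: LiTMP (2 equiv), THF, −78 °C (23 → 24); PhCOCl, −78 → 0 °C
Reagents that add atoms: benzoyl chloride, O=C(Cl)c1ccccc1
Why: Bridgehead lithiation and acylation, the established way of placing the acyl group on C1 of bicyclic acylphloroglucinol cores: the C1 hydrogen lies between the C2 and C9 carbonyl groups and is the only acidic one. The pyramidal carbanion cannot react as an O-nucleophilic enolate and is benzoylated on carbon with retention.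

## Compound list

1 | 3,3-dimethylglutaric anhydride | CC1(C)CC(=O)OC(=O)C1 | starting material
2 | 3,3-dimethylpentane-1,5-diol | OCCC(C)(C)CCO | intermediate
3 | 5-[(tert-butyldimethylsilyl)oxy]-3,3-dimethylpentan-1-ol | CC(C)(C)[Si](C)(C)OCCC(C)(C)CCO | intermediate
4 | [(5-bromo-3,3-dimethylpentyl)oxy](tert-butyl)dimethylsilane | CC(C)(C)[Si](C)(C)OCCC(C)(C)CCBr | intermediate
5 | 4,4-dimethylcyclohex-2-en-1-one | CC1(C)CCC(=O)C=C1 | starting material
6 | (1S)-4,4-dimethylcyclohex-2-en-1-ol | O[C@@H]1C=CC(C)(C)CC1 | intermediate
7 | (1S)-4,4-dimethylcyclohex-2-en-1-yl pyridine-2-carboxylate | O=C(O[C@@H]1C=CC(C)(C)CC1)c1ccccn1 | intermediate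
8 | {5-[(tert-butyldimethylsilyl)oxy]-3,3-dimethylpentyl}magnesium bromide | CC(C)(C)[Si](C)(C)OCCC(C)(C)CC[Mg]Br | intermediate (not isolated)
9 | tert-butyl({5-[(1R)-6,6-dimethylcyclohex-2-en-1-yl]-3,3-dimethylpentyl}oxy)dimethylsilane | CC(C)(C)[Si](C)(C)OCCC(C)(C)CC[C@@H]1C=CCCC1(C)C | intermediate
10 | 5-[(1R)-6,6-dimethylcyclohex-2-en-1-yl]-3,3-dimethylpentan-1-ol | OCCC(C)(C)CC[C@@H]1C=CCCC1(C)C | intermediate
11 | (3R)-3-(5-iodo-3,3-dimethylpentyl)-4,4-dimethylcyclohex-1-ene | ICCC(C)(C)CC[C@@H]1C=CCCC1(C)C | intermediate
12 | methyl acetoacetate | COC(=O)CC(C)=O | starting material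
13 | methyl 2-acetyl-7-[(1R)-6,6-dimethylcyclohex-2-en-1-yl]-5,5-dimethylheptanoate (C2 epimers) | COC(=O)C(C(C)=O)CCC(C)(C)CC[C@@H]1C=CCCC1(C)C | intermediate
14 | methyl 2-diazo-7-[(1R)-6,6-dimethylcyclohex-2-en-1-yl]-5,5-dimethylheptanoate | COC(=O)C(=[N+]=[N-])CCC(C)(C)CC[C@@H]1C=CCCC1(C)C | intermediate
15 | methyl (1R,2S)-2-{[(1R)-6,6-dimethylcyclohex-2-en-1-yl]methyl}-3,3-dimethylcyclopentane-1-carboxylate (ester trans to the C10 arm; the (1S,2S) epimer, if formed, is carried on) | COC(=O)[C@@H]1CCC(C)(C)[C@H]1C[C@@H]1C=CCCC1(C)C | intermediate
16 | lithium enolate of 15 (C3 planar, C11 and C7 unchanged) | [Li+].COC([O-])=C1CCC(C)(C)[C@H]1C[C@@H]1C=CCCC1(C)C | intermediate (not isolated)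
17 | methyl (1S,2R)-2-{[(1R)-6,6-dimethylcyclohex-2-en-1-yl]methyl}-1-formyl-3,3-dimethylcyclopentane-1-carboxylate (formyl trans, ester cis to the C10 arm) | COC(=O)[C@@]1(C=O)CCC(C)(C)[C@H]1C[C@@H]1C=CCCC1(C)C | intermediate
18 | methyl (1S,2R)-2-{[(1R)-6,6-dimethyl-4-oxocyclohex-2-en-1-yl]methyl}-1-formyl-3,3-dimethylcyclopentane-1-carboxylate | COC(=O)[C@@]1(C=O)CCC(C)(C)[C@H]1C[C@@H]1C=CC(=O)CC1(C)C | intermediate
19 | tricyclic hydroxy keto ester: ring B cyclohexanone (C9=O) bridged from C5 to C7 by C4H(OH)–C3–C11–C10, ring D on C3–C11, CO2Me on C3 cis to C10, C5–H; C3, C5, C7, C11 as in the target, C4 epimers | O=C1CC(C)(C)[C@@H]2C[C@@H]3C(C)(C)CC[C@@]3(C(=O)OC)C(O)[C@H]1C2 | intermediate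
20 | tricyclic β-diketo ester: as 19 with C4 as ketone | O=C1CC(C)(C)[C@@H]2C[C@@H]3C(C)(C)CC[C@@]3(C(=O)OC)C(=O)[C@H]1C2 | intermediate
21 | geranyl acetate, (2E)-3,7-dimethylocta-2,6-dien-1-yl acetate | CC(=O)OC/C=C(\C)CCC=C(C)C | starting material
22 | C5-geranyl tricyclic β-diketo ester: as 20 with the (2E)-geranyl group on C5 in place of hydrogen | O=C1CC(C)(C)[C@@H]2C[C@@H]3C(C)(C)CC[C@@]3(C(=O)OC)C(=O)[C@@]1(C/C=C(\C)CCC=C(C)C)C2 | intermediate
23 | debenzoyl target: homoadamantane 2,4,9-trione with ring D, geranyl on C5 and hydrogen on C1 | CC(C)=CCC/C(C)=C/C[C@@]12C[C@H]3C[C@@H]4C(C)(C)CC[C@]4(C1=O)C(=O)[C@@H](C2=O)C3(C)C | intermediate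
24 | C1-lithio derivative of 23 | CC(C)=CCC/C(C)=C/C[C@@]12C[C@H]3C[C@@H]4C(C)(C)CC[C@]4(C1=O)C(=O)[C@@]([Li])(C2=O)C3(C)C | intermediate (not isolated)
25 | CNP0168637.1 | CC(C)=CCC/C(C)=C/C[C@@]12C[C@H]3C[C@@H]4C(C)(C)CC[C@]4(C1=O)C(=O)[C@@](C(=O)c1ccccc1)(C2=O)C3(C)C | target

## Step count and risks

Total: 18 steps. Longest linear sequence: 16 steps (steps 1–3 and 6–18, from 1); steps 4 and 5 form the second branch from 5 and join at step 6. One protecting group is used.

**Step 11 (key step).** The most likely failure is 1,2-hydride migration from C14 overtaking insertion at the temperature that the unactivated C11–H, flanked by the quaternary C12, requires. Next come weak discrimination between the two C11 hydrogens and some insertion into the C12 methyl groups. Fallback (from 10, returning at 15): the carbenoid is changed to the acceptor/acceptor type, for which hydride shift is not a competitor.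
- Alcohol 10 would be oxidised (TEMPO, PhI(OAc)2, aqueous MeCN) to 5-[(1R)-6,6-dimethylcyclohex-2-en-1-yl]-3,3-dimethylpentanoic acid F1.
- The imidazolide of the acid would be homologated with potassium methyl malonate and MgCl2 to the β-keto ester F2, and p-ABSA with Et3N would give the diazo keto ester F3.
- The Rh2(PTTL)4 enantiomer chosen for the required C11 configuration (or Rh2(OAc)4 with separation of the C11 diastereomers) would close ring D by the same C3–C11 insertion to the 2-oxocyclopentanecarboxylate F4, with C14 as a ketone.
- The ketone would be removed through the enol triflate F5 (NaH, PhNTf2), reduction to the cyclopentene ester F6 (Pd(OAc)2, PPh3, Bu3N, HCO2H) and conjugate reduction with Mg in MeOH. This returns 15 as a C3 epimer mixture, which step 12 planarises.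

**Step 17.** The Claisen closure may reverse: the product cannot enolise, so the methoxide set free can reopen the trione by retro-Claisen attack, and the hindered C1 enolate may be acylated slowly or on oxygen. Fallback (from 19, returning at 23): ring A is closed by aldol addition and oxidation, so that no alkoxide is released into the cage.
- Aldol 19 would be reduced with LiAlH4 to the triol F7 and oxidised with Dess–Martin periodinane to the keto aldehyde F8, in which C2 is an aldehyde and C4 and C9 are ketones.
- C5 would be geranylated as in step 16 to give the C5-geranyl keto aldehyde F9.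
- LiN(SiMe3)2 would form the C1 enolate, which adds to the C2 aldehyde to give the cage aldol F10; Dess–Martin oxidation of F10 delivers 23.

**Step 13.** Hydrogen abstraction at the tertiary C7–H, oxygen delivery at C6 (transposed enone) or slow over-oxidation of the aldehyde may erode the regioselectivity. Fallback (from 17, returning at 18): oxygen is delivered by an ene reaction and a [2,3]-sigmatropic shift, which restore the alkene at C5=C6 and cannot transpose it. SeO2 (catalytic) with t-BuOOH in CH2Cl2 should hydroxylate the methylene C9 in preference to the methine C7 and give the allylic alcohol F11; Dess–Martin periodinane would then oxidise F11 to 18.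

**Step 14.** Direct reduction of the aldehyde by the copper hydride, or protonation of the copper enolate before the slower seven-membered aldol closure, would give simple reduction products and lose the regiochemical control over C5. Fallback (from 18, returning at 19): the C5 enolate is generated by conjugate addition of a removable sulfur nucleophile in place of hydride, which leaves the aldehyde untouched. Me2AlSPh in CH2Cl2 at −78 °C would add to C6, and the aluminium enolate would close ring C to the 6-phenylsulfanyl aldol F12; Bu3SnH with AIBN would then remove sulfur and give 19.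

**Step 6.** Substitution at the carbinol carbon in place of the γ-carbon, which is flanked by the gem-dimethyl carbon, or loss of anti selectivity, would give regioisomers or lower the enantiomeric purity at C7. Fallback (from 5 and 8, returning at 9): C7 is set by catalyst-controlled conjugate addition in place of chirality transfer. Grignard reagent 8 would be added to enone 5 with CuBr·SMe2 and a chiral ferrocenyl diphosphine, and the magnesium enolate trapped with PhNTf2 as the enol triflate F13. Reduction of F13 with Pd(OAc)2, PPh3, Bu3N and HCO2H gives 9, with the alkene at C5=C6 because the enolate is formed regiospecifically.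

## Further compounds

F1 | step 11 | 5-[(1R)-6,6-dimethylcyclohex-2-en-1-yl]-3,3-dimethylpentanoic acid | OC(=O)CC(C)(C)CC[C@@H]1C=CCCC1(C)C
F2 | step 11 | methyl 7-[(1R)-6,6-dimethylcyclohex-2-en-1-yl]-5,5-dimethyl-3-oxoheptanoate | COC(=O)CC(=O)CC(C)(C)CC[C@@H]1C=CCCC1(C)C
F3 | step 11 | methyl 2-diazo-7-[(1R)-6,6-dimethylcyclohex-2-en-1-yl]-5,5-dimethyl-3-oxoheptanoate | COC(=O)C(=[N+]=[N-])C(=O)CC(C)(C)CC[C@@H]1C=CCCC1(C)C
F4 | step 11 | methyl (5S)-5-{[(1R)-6,6-dimethylcyclohex-2-en-1-yl]methyl}-4,4-dimethyl-2-oxocyclopentane-1-carboxylate (C1 epimers) | COC(=O)C1C(=O)CC(C)(C)[C@H]1C[C@@H]1C=CCCC1(C)C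
F5 | step 11 | methyl (5R)-5-{[(1R)-6,6-dimethylcyclohex-2-en-1-yl]methyl}-4,4-dimethyl-2-{[(trifluoromethyl)sulfonyl]oxy}cyclopent-1-ene-1-carboxylate | COC(=O)C1=C(OS(=O)(=O)C(F)(F)F)CC(C)(C)[C@H]1C[C@@H]1C=CCCC1(C)C
F6 | step 11 | methyl (5R)-5-{[(1R)-6,6-dimethylcyclohex-2-en-1-yl]methyl}-4,4-dimethylcyclopent-1-ene-1-carboxylate | COC(=O)C1=CCC(C)(C)[C@H]1C[C@@H]1C=CCCC1(C)C
F7 | step 17 | tricyclic triol: 19 with C9 as carbinol and the ester reduced to CH2OH (C4 and C9 epimers) | OC1CC(C)(C)[C@@H]2C[C@@H]3C(C)(C)CC[C@@]3(CO)C(O)[C@H]1C2
F8 | step 17 | tricyclic keto aldehyde: 20 with a formyl group on C3 in place of the ester | O=C1CC(C)(C)[C@@H]2C[C@@H]3C(C)(C)CC[C@@]3(C=O)C(=O)[C@H]1C2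
F9 | step 17 | C5-geranyl tricyclic keto aldehyde: 22 with a formyl group on C3 in place of the ester | O=C1CC(C)(C)[C@@H]2C[C@@H]3C(C)(C)CC[C@@]3(C=O)C(=O)[C@@]1(C/C=C(\C)CCC=C(C)C)C2
F10 | step 17 | cage aldol: 23 with C2 as carbinol (C2 epimers) | CC(C)=CCC/C(C)=C/C[C@@]12C[C@H]3C[C@@H]4C(C)(C)CC[C@]4(C1=O)C(O)[C@@H](C2=O)C3(C)C
F11 | step 13 | methyl (1S,2R)-1-formyl-2-{[(1R)-4-hydroxy-6,6-dimethylcyclohex-2-en-1-yl]methyl}-3,3-dimethylcyclopentane-1-carboxylate (carbinol epimers) | COC(=O)[C@@]1(C=O)CCC(C)(C)[C@H]1C[C@@H]1C=CC(O)CC1(C)C
F12 | step 14 | 6-phenylsulfanyl tricyclic aldol: 19 with SPh on C6 (C4 and C6 epimers) | O=C1CC(C)(C)[C@@H]2C[C@@H]3C(C)(C)CC[C@@]3(C(=O)OC)C(O)[C@H]1C2Sc1ccccc1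
F13 | step 6 | (3R)-3-{5-[(tert-butyldimethylsilyl)oxy]-3,3-dimethylpentyl}-4,4-dimethylcyclohex-1-en-1-yl trifluoromethanesulfonate | CC(C)(C)[Si](C)(C)OCCC(C)(C)CC[C@@H]1C=C(OS(=O)(=O)C(F)(F)F)CCC1(C)C
A1 | alternative 1 | 13,14-didehydro target (ring D as cyclopentene) | CC(C)=CCC/C(C)=C/C[C@@]12C[C@H]3C[C@@H]4C(C)(C)C=C[C@]4(C1=O)C(=O)[C@@](C(=O)c1ccccc1)(C2=O)C3(C)C
A2 | alternative 1 | ring A/ring B trione enol with benzoyl on C1, geranyl on C5, (Z)-2-(trimethylsilyl)vinyl on C3 and a 2,3-epoxy-3-methylbutyl group on C7 | CC(C)=CCC/C(C)=C/C[C@]12C[C@@H](C[C@@H]3OC3(C)C)C(C)(C)[C@](C(=O)c3ccccc3)(C1=O)C(O)=C(/C=C\[Si](C)(C)C)C2=O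
A3 | alternative 2 | bicyclo[5.3.0]decadiene with rings E and D and the C7 tert-butyldimethylsilyl enol ether | CC1(C)CC=C2CCC(C)(C)[C@H]2C=C1O[Si](C)(C)C(C)(C)C
A4 | alternative 2 | tert-butyl{[1-((1E)-3,3-dimethylhept-1-en-6-yn-1-yl)-2,2-dimethylcyclopropyl]oxy}dimethylsilane (racemic) | C#CCCC(C)(C)/C=C/C1(O[Si](C)(C)C(C)(C)C)CC1(C)C
A5 | alternative 3 | rings A, E and D with C1–H, the C4/C5 enol and the C7 methylene | CC(C)=CCC/C(C)=C/CC1=C(O)[C@]23CCC(C)(C)[C@H]2CC(=C)C(C)(C)[C@H](C1=O)C3=O
A6 | alternative 3 | 2-[(2E)-3,7-dimethylocta-2,6-dien-1-yl]propanedioyl dichloride | CC(C)=CCC/C(C)=C/CC(C(Cl)=O)C(Cl)=O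
A7 | alternative 3 | C2 trimethylsilyl enol ether of the ring E/ring D bicycle with C7 methylene | C[Si](C)(C)OC1=C2CCC(C)(C)[C@H]2CC(=C)C(C)(C)C1
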